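**Strategy.** The two tertiary hydroxyls on the saturated ring B (C5' and C6') are trans, the signature of anti-opening of a C5–C6 oxirane; C6 also bears the exocyclic carbon C7, so with C7 as CH2OH the ring alkene C5=C6 is an allylic alcohol. Titanium–tartrate epoxidation of β-cyclogeraniol, an achiral tetrasubstituted cyclohexenylmethanol obtained by reducing β-cyclocitral, therefore closes the oxirane and sets C5 and C6 in one operation; water then inverts C5 alone. The derived dihydroxy aldehyde is extended to a C15 dienal and united by Wittig olefination with a C25 phosphonium salt carrying the acetylenic ring A, itself made from ketoisophorone via an enol triflate and Sonogashira coupling.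

Key step: step 2

Remark: carotenoid locants are used (C5, C6, C7 of the ring B fragment become C5', C6', C7' of the target), and dialdehyde 22, phosphonate 7 (sold as an E/Z mixture) and enynol 18 are assumed to be purchasable polyene building blocks.

**Ring B fragment**

Step 1
Reactants: 1 β-cyclocitral
Product: 2 β-cyclogeraniol
Conditions: NaBH4, MeOH, 0 °C
Reagents that add atoms: none
Why: Borohydride 1,2-reduction of a hindered conjugated aldehyde (carbonyl hydride reduction) should leave the tetrasubstituted ring alkene untouched and creates no stereocentre.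

Step 2
Reactants: 2 β-cyclogeraniol; 3 tert-butyl hydroperoxide
Product: 4 β-cyclogeraniol (5S,6S)-5,6-epoxide, i.e. [(1S,6S)-2,2,6-trimethyl-7-oxabicyclo[4.1.0]heptan-1-yl]methanol
Conditions: Ti(OiPr)4 (0.10 equiv), L-(+)-diethyl tartrate (0.12 equiv), t-BuOOH (2 equiv, anhydrous), 4 Å molecular sieves, CH2Cl2, −20 °C
Reagents that add atoms: tert-butyl hydroperoxide (3), CC(C)(C)OO
Why: Katsuki–Sharpless asymmetric epoxidation: the C7 alkoxide of 2 and the peroxide replace isopropoxide ligands on the dimeric titanium tartrate (tetravalent titanium), and the titanium-bound peroxide oxygen is transferred to C5=C6 in one concerted step. The closest known reaction type is the titanium–tartrate epoxidation of fully substituted cyclohexenylmethanols, so this is known chemistry applied to 2. The oxirane (O–C5–C6) closes by syn addition of a single oxygen atom to both alkene carbons at once, which makes it cis-fused to the cyclohexane by necessity. C5 and C6 become stereocentres together and both are fixed by the L-(+)-tartrate ligand, which for a primary allylic alcohol oriented like (E)-hex-2-en-1-ol delivers oxygen to the face that gives the S,S-epoxide, here (5S,6S), the face of the 6-OH of the target. The only selectivity required is between the two alkene faces, since 2 is achiral with one alkene and one hydroxyl; it is secured by the C7 hydroxyl, which ties the alkene to the chiral metal centre, while the small cis-methyl on C5 keeps the substrate within the range the catalyst tolerates.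

Step 3
Reactants: 4 epoxy alcohol
Product: 5 (1S,2R)-1-(hydroxymethyl)-2,6,6-trimethylcyclohexane-1,2-diol (trans-5,6-diol with C7 as CH2OH)
Conditions: aq. HClO4 (about 6%), THF, 0 °C → rt
Reagents that add atoms: water, O
Why: Acid-catalysed anti hydrolysis of an epoxide (borderline SN1/SN2 opening): water should attack the protonated oxirane from the rear at C5, which bears positive charge better and is neither screened by the C1 gem-dimethyl group nor deactivated by the C7 oxygen, so C5 is inverted while the C6–O bond and its configuration are kept, giving the trans-diol.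

Step 4
Reactants: 5 triol
Product: 6 (1R,2R)-1,2-dihydroxy-2,6,6-trimethylcyclohexane-1-carbaldehyde
Conditions: 2-iodoxybenzoic acid (IBX, 1.5 equiv), DMSO, rt; used at once
Reagents that add atoms: none
Why: IBX oxidation of the only oxidisable (primary) alcohol; IBX oxidises diol-containing substrates without glycol cleavage and the two tertiary hydroxyls are inert, so no stereocentre is touched.

Step 5
Reactants: 6 dihydroxy aldehyde; 7 triethyl 3-methyl-4-phosphonocrotonate
Product: 9 ethyl (2E,4E)-5-[(1R,2R)-1,2-dihydroxy-2,6,6-trimethylcyclohexyl]-3-methylpenta-2,4-dienoate, via lithiated phosphonate 8 (not isolated)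
Conditions: 7 (2.2 equiv), LiN(SiMe3)2 (2.1 equiv), THF, −78 °C; then 6, −78 → 0 °C
Reagents that add atoms: triethyl 3-methyl-4-phosphonocrotonate (7), CCOC(=O)/C=C(\C)CP(=O)(OCC)OCC
Why: Horner–Wadsworth–Emmons olefination with the vinylogous phosphonate: the pre-formed stabilised carbanion is too weak a base to deprotonate the tertiary hydroxyls appreciably, adds to the aldehyde and loses phosphate to give the E C7=C8 bond, while the 9E trisubstituted alkene should prevail through equilibration of the allylic anion (minor 9Z ester removed by chromatography).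

Step 6
Reactants: 9 dihydroxy dienoate
Product: 10 (1R,2R)-1-[(1E,3E)-5-hydroxy-3-methylpenta-1,3-dien-1-yl]-2,6,6-trimethylcyclohexane-1,2-diol
Conditions: i-Bu2AlH (5 equiv), CH2Cl2, −78 → 0 °C; aq. KNaC4H4O6 work-up
Reagents that add atoms: none
Why: Aluminium hydride reduction of a conjugated ester to the allylic alcohol by 1,2-hydride delivery; excess reagent covers the two free hydroxyls and the diene geometry is not affected.

Step 7
Reactants: 10 dienyl triol
Product: 11 (2E,4E)-5-[(1R,2R)-1,2-dihydroxy-2,6,6-trimethylcyclohexyl]-3-methylpenta-2,4-dienal (C15 dienal of ring B)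
Conditions: MnO2 (excess), CH2Cl2, rt
Reagents that add atoms: none
Why: MnO2 oxidation is selective for the primary allylic alcohol, and its neutral heterogeneous conditions should spare the tertiary hydroxyls and the acid-sensitive 6-hydroxy diene.

**Ring A fragment**

Step 8
Reactants: 12 ketoisophorone
Product: 13 (6R)-2,2,6-trimethylcyclohexane-1,4-dione ((R)-levodione)
Conditions: ene-reductase OYE2 (Old Yellow Enzyme), NADP+ (cat.), glucose dehydrogenase, D-glucose, KH2PO4/K2HPO4 buffer pH 7.0, 30 °C
Reagents that add atoms: none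
Why: Enzymatic asymmetric alkene reduction (the isolated-enzyme form of the baker's yeast reduction of this enedione): flavin hydride and an active-site proton add across the activated C=C, and the enzyme pocket should set C6 as R.

Step 9
Reactants: 13 (R)-levodione
Product: 14 (4R,6R)-4-hydroxy-2,2,6-trimethylcyclohexan-1-one (trans-actinol)
Conditions: LiBH(s-Bu)3 (1.05 equiv), THF, −78 °C; aqueous work-up; recrystallisation
Reagents that add atoms: none
Why: Diastereoselective ketone reduction with a bulky trialkylborohydride: only the unhindered C4 carbonyl should react (C1 lies between a quaternary and a tertiary carbon), and equatorial attack, enforced by the axial methyl of the gem-dimethyl group as in 3,3,5-trimethylcyclohexanone, should give the 4R alcohol trans to the 6-methyl, with any cis isomer removed by crystallisation.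

Step 10
Reactants: 14 trans-actinol
Product: 15 (4R,6R)-2,2,6-trimethyl-4-[(triethylsilyl)oxy]cyclohexan-1-one
Conditions: Et3SiCl, imidazole, CH2Cl2, 0 °C → rt
Reagents that add atoms: chlorotriethylsilane, CC[Si](Cl)(CC)CC
Why: Imidazole-mediated silylation of a secondary alcohol; the triethylsilyl ether withstands enolate, triflation and cross-coupling conditions yet is shed by the acidic methanol of step 13.

Step 11
Reactants: 15 silyl-protected ketone
Product: 17 (4R)-2,6,6-trimethyl-4-[(triethylsilyl)oxy]cyclohex-1-en-1-yl trifluoromethanesulfonate, via lithium enolate 16 (not isolated)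
Conditions: LiN(i-Pr)2, THF, −78 → 0 °C; then PhNTf2, 0 °C → rt
Reagents that add atoms: N-phenylbis(trifluoromethanesulfonimide), O=S(=O)(N(c1ccccc1)S(=O)(=O)C(F)(F)F)C(F)(F)F
Why: Enolate formation and O-sulfonylation (enol triflate synthesis): the ketone has a single α-hydrogen, at C6, so only the tetrasubstituted enol triflate can form, which deliberately erases the C6 stereocentre and leaves C4 untouched.

Step 12
Reactants: 17 enol triflate; 18 (2E)-3-methylpent-2-en-4-yn-1-ol
Product: 19 (2E)-3-methyl-5-{(4R)-2,6,6-trimethyl-4-[(triethylsilyl)oxy]cyclohex-1-en-1-yl}pent-2-en-4-yn-1-ol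
Conditions: Pd(PPh3)4 (5 mol%), CuI (10 mol%), i-Pr2NH, DMF, rt → 50 °C
Reagents that add atoms: none
Why: Sonogashira coupling of a vinyl triflate with a terminal alkyne (oxidative addition to zerovalent palladium, copper acetylide transmetalation, reductive elimination), a coupling established for 2,6,6-trimethylcyclohexenyl triflates, with the E geometry of the enyne partner retained.

Step 13
Reactants: 19 silyl-protected C15 enynol
Product: 21 {(2E)-5-[(4R)-4-hydroxy-2,6,6-trimethylcyclohex-1-en-1-yl]-3-methylpent-2-en-4-yn-1-yl}triphenylphosphonium bromide, via desilylated enyne diol 20 (not isolated)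
Conditions: PPh3·HBr (1.2 equiv), MeOH, rt; crystallisation
Reagents that add atoms: triphenylphosphonium bromide (PPh3·HBr), [Br-].[PH+](c1ccccc1)(c1ccccc1)c1ccccc1
Why: Phosphonium salt formation from an allylic alcohol (SN1-type: protonation, loss of water, capture of the delocalised allyl–propargyl cation by PPh3 at the primary terminus); the acidic methanol should first methanolyse the silyl ether, and the 9E salt is the isomer expected to crystallise.

Step 14
Reactants: 21 C15 phosphonium bromide; 22 (2E,4E,6E)-2,7-dimethylocta-2,4,6-trienedial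
Product: 24 (2E,4E,6E,8E,10E)-13-[(4R)-4-hydroxy-2,6,6-trimethylcyclohex-1-en-1-yl]-2,7,11-trimethyltrideca-2,4,6,8,10-pentaen-12-ynal, via C15 ylide 23 (not isolated)
Conditions: 22 (3 equiv), NaOMe (MeOH) added slowly to 21 and 22, CH2Cl2, 0 °C → rt; crystallisation
Reagents that add atoms: none
Why: Wittig olefination of a semi-stabilised allylic ylide with a dialdehyde kept in excess so that one formyl group reacts; the new C11=C12 bond should form as an E/Z mixture from which the hindered Z isomer relaxes to E on gentle warming or is removed on crystallisation.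

Step 15
Reactants: 24 C25 hydroxy aldehyde
Product: 25 (2E,4E,6E,8E,10E)-13-[(4R)-4-hydroxy-2,6,6-trimethylcyclohex-1-en-1-yl]-2,7,11-trimethyltrideca-2,4,6,8,10-pentaen-12-yn-1-ol
Conditions: NaBH4, MeOH/CH2Cl2, 0 °C
Reagents that add atoms: none
Why: Borohydride 1,2-reduction of a polyenal to the primary allylic alcohol; polyene, alkyne and secondary hydroxyl are inert.

Step 16
Reactants: 25 C25 diol
Product: 26 C25 triphenylphosphonium bromide (PPh3+ on the terminal CH2 of 25)
Conditions: PPh3·HBr, MeOH/CH2Cl2, 0 °C → rt
Reagents that add atoms: triphenylphosphonium bromide (PPh3·HBr), [Br-].[PH+](c1ccccc1)(c1ccccc1)c1ccccc1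
Why: Phosphonium salt formation from a polyenyl alcohol, the SN1-type process by which retinol-type alcohols give their Wittig salts: PPh3 captures the polyenyl cation at the unhindered primary terminus, and the acid never meets the acid-sensitive diol fragment.

**Union**

Step 17
Reactants: 26 C25 phosphonium bromide; 11 C15 dienal of ring B
Product: 28 (3R,5'R,6'R)-7,8-didehydro-5',6'-dihydro-β,β-carotene-3,5',6'-triol (all-E; target), via C25 ylide 27 (not isolated)
Conditions: 26 (1.2 equiv), NaOMe (MeOH), CH2Cl2, 0 °C → rt; then EtOH, about 50 °C, dark, argon; crystallisation or preparative HPLC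
Reagents that add atoms: none
Why: Wittig olefination between a polyenyl ylide and a dienal, tolerant of free hydroxyls under methoxide conditions; the new C11'=C12' bond should form as an E/Z mixture whose hindered Z isomer should isomerise to E on mild warming, kept gentle so that the 9E enyne geometry and all three stereocentres stay intact.

**Compound list**

1 | β-cyclocitral (2,6,6-trimethylcyclohex-1-ene-1-carbaldehyde) | CC1=C(C=O)C(C)(C)CCC1 | starting material
2 | β-cyclogeraniol ((2,6,6-trimethylcyclohex-1-en-1-yl)methanol) | CC1=C(CO)C(C)(C)CCC1 | intermediate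
3 | tert-butyl hydroperoxide | CC(C)(C)OO | starting material
4 | [(1S,6S)-2,2,6-trimethyl-7-oxabicyclo[4.1.0]heptan-1-yl]methanol | OC[C@@]1(O2)C(C)(C)CCC[C@@]12C | intermediate
5 | (1S,2R)-1-(hydroxymethyl)-2,6,6-trimethylcyclohexane-1,2-diol | OC[C@@]1(O)C(C)(C)CCC[C@@]1(C)O | intermediate
6 | (1R,2R)-1,2-dihydroxy-2,6,6-trimethylcyclohexane-1-carbaldehyde | O=C[C@@]1(O)C(C)(C)CCC[C@@]1(C)O | intermediate
7 | ethyl (2E)-4-(diethoxyphosphoryl)-3-methylbut-2-enoate (drawn 2E; supplied as E/Z mixture) | CCOC(=O)/C=C(\C)CP(=O)(OCC)OCC | starting material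
8 | lithium salt of the carbanion of 7 | [Li+].CCOC(=O)C=C(C)[CH-]P(=O)(OCC)OCC | intermediate
9 | ethyl (2E,4E)-5-[(1R,2R)-1,2-dihydroxy-2,6,6-trimethylcyclohexyl]-3-methylpenta-2,4-dienoate | CCOC(=O)/C=C(C)/C=C/[C@@]1(O)C(C)(C)CCC[C@@]1(C)O | intermediate
10 | (1R,2R)-1-[(1E,3E)-5-hydroxy-3-methylpenta-1,3-dien-1-yl]-2,6,6-trimethylcyclohexane-1,2-diol | OC/C=C(C)/C=C/[C@@]1(O)C(C)(C)CCC[C@@]1(C)O | intermediate
11 | (2E,4E)-5-[(1R,2R)-1,2-dihydroxy-2,6,6-trimethylcyclohexyl]-3-methylpenta-2,4-dienal | O=C/C=C(C)/C=C/[C@@]1(O)C(C)(C)CCC[C@@]1(C)O | intermediate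
12 | ketoisophorone (2,6,6-trimethylcyclohex-2-ene-1,4-dione) | CC1=CC(=O)CC(C)(C)C1=O | starting material
13 | (6R)-2,2,6-trimethylcyclohexane-1,4-dione | C[C@@H]1CC(=O)CC(C)(C)C1=O | intermediate
14 | (4R,6R)-4-hydroxy-2,2,6-trimethylcyclohexan-1-one | C[C@@H]1C[C@@H](O)CC(C)(C)C1=O | intermediate
15 | (4R,6R)-2,2,6-trimethyl-4-[(triethylsilyl)oxy]cyclohexan-1-one | C[C@@H]1C[C@@H](O[Si](CC)(CC)CC)CC(C)(C)C1=O | intermediate
16 | lithium (4R)-2,6,6-trimethyl-4-[(triethylsilyl)oxy]cyclohex-1-en-1-olate | [Li+].CC1=C([O-])C(C)(C)C[C@H](O[Si](CC)(CC)CC)C1 | intermediate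
17 | (4R)-2,6,6-trimethyl-4-[(triethylsilyl)oxy]cyclohex-1-en-1-yl trifluoromethanesulfonate | CC1=C(OS(=O)(=O)C(F)(F)F)C(C)(C)C[C@H](O[Si](CC)(CC)CC)C1 | intermediate
18 | (2E)-3-methylpent-2-en-4-yn-1-ol | C#C/C(C)=C/CO | starting material
19 | (2E)-3-methyl-5-{(4R)-2,6,6-trimethyl-4-[(triethylsilyl)oxy]cyclohex-1-en-1-yl}pent-2-en-4-yn-1-ol | CC1=C(C#C/C(C)=C/CO)C(C)(C)C[C@H](O[Si](CC)(CC)CC)C1 | intermediate
20 | (2E)-5-[(4R)-4-hydroxy-2,6,6-trimethylcyclohex-1-en-1-yl]-3-methylpent-2-en-4-yn-1-ol | CC1=C(C#C/C(C)=C/CO)C(C)(C)C[C@H](O)C1 | intermediate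
21 | {(2E)-5-[(4R)-4-hydroxy-2,6,6-trimethylcyclohex-1-en-1-yl]-3-methylpent-2-en-4-yn-1-yl}triphenylphosphonium bromide | [Br-].CC1=C(C#C/C(C)=C/C[P+](c2ccccc2)(c2ccccc2)c2ccccc2)C(C)(C)C[C@H](O)C1 | intermediate
22 | (2E,4E,6E)-2,7-dimethylocta-2,4,6-trienedial | O=C/C(C)=C/C=C/C=C(C)/C=O | starting material
23 | ylide of 21 (triphenylphosphoranylidene at the former CH2P carbon) | CC1=C(C#C/C(C)=C/C=P(c2ccccc2)(c2ccccc2)c2ccccc2)C(C)(C)C[C@H](O)C1 | intermediate
24 | (2E,4E,6E,8E,10E)-13-[(4R)-4-hydroxy-2,6,6-trimethylcyclohex-1-en-1-yl]-2,7,11-trimethyltrideca-2,4,6,8,10-pentaen-12-ynal | CC1=C(C#C/C(C)=C/C=C/C(C)=C/C=C/C=C(C)/C=O)C(C)(C)C[C@H](O)C1 | intermediate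
25 | (2E,4E,6E,8E,10E)-13-[(4R)-4-hydroxy-2,6,6-trimethylcyclohex-1-en-1-yl]-2,7,11-trimethyltrideca-2,4,6,8,10-pentaen-12-yn-1-ol | CC1=C(C#C/C(C)=C/C=C/C(C)=C/C=C/C=C(C)/CO)C(C)(C)C[C@H](O)C1 | intermediate
26 | {(2E,4E,6E,8E,10E)-13-[(4R)-4-hydroxy-2,6,6-trimethylcyclohex-1-en-1-yl]-2,7,11-trimethyltrideca-2,4,6,8,10-pentaen-12-yn-1-yl}triphenylphosphonium bromide | [Br-].CC1=C(C#C/C(C)=C/C=C/C(C)=C/C=C/C=C(C)/C[P+](c2ccccc2)(c2ccccc2)c2ccccc2)C(C)(C)C[C@H](O)C1 | intermediate
27 | ylide of 26 | CC1=C(C#C/C(C)=C/C=C/C(C)=C/C=C/C=C(C)/C=P(c2ccccc2)(c2ccccc2)c2ccccc2)C(C)(C)C[C@H](O)C1 | intermediate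
28 | (3R,5'R,6'R)-7,8-didehydro-5',6'-dihydro-β,β-carotene-3,5',6'-triol, all-E | CC1=C(C#C/C(C)=C/C=C/C(C)=C/C=C/C=C(C)/C=C/C=C(C)/C=C/[C@@]2(O)C(C)(C)CCC[C@@]2(C)O)C(C)(C)C[C@H](O)C1 | target

**Step count.** Total: 17 steps. Longest linear sequence: 10 steps (steps 8–17, from ketoisophorone 12). The ring B branch is 8 steps (steps 1–7 and 17).

**Steps most likely to fail**

Step 2. Turnover may be slow and the discrimination between the two alkene faces incomplete at the hindered tetrasubstituted alkene, which would lower the enantiomeric purity of everything downstream. The fallback replaces asymmetric catalysis by resolution. Setting out from 2, hydroxyl-directed epoxidation with VO(acac)2 and t-BuOOH in CH2Cl2 gives the racemic epoxy alcohol F1. Esterification with (2S)-2-methoxy-2-phenylacetic acid (DCC, DMAP, CH2Cl2) gives two diastereomeric esters, from which the ester of the (1S,6S)-epoxy alcohol F2 is separated by chromatography or crystallisation. LiOH in aqueous THF then releases 4, where the route is rejoined.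

Step 5. Addition to the neopentyl-type aldehyde may be sluggish, and base-induced retro-aldol cleavage or α-ketol rearrangement of the dihydroxy aldehyde may compete with olefination. The fallback is a base-free, two-stage chain extension. Setting out from 6, Wittig reaction with the stabilised ylide 1-(triphenylphosphoranylidene)propan-2-one in toluene at 80 °C gives the enone F3. HWE reaction of its methyl ketone with the pre-formed sodium salt of triethyl phosphonoacetate (NaH, THF) then gives ester 9 after removal of the 9Z isomer, so the route is rejoined at 9.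

Step 17. E/Z control at the new C11'=C12' bond may be poor, and the thermal correction may erode the 9E geometry next to the alkyne, leaving a mixture of geometric isomers. The fallback is an HWE union with reversed polarity. Setting out from 10, the primary allylic hydroxyl is converted by N-chlorosuccinimide and Me2S (CH2Cl2, −20 °C) into the allylic chloride F4. Michaelis–Becker reaction with NaP(O)(OEt)2 in THF gives the allylic phosphonate F5. Its anion (NaN(SiMe3)2, THF, −78 → 0 °C) should condense E-selectively with C25 aldehyde 24 to give target 28 directly, so the fallback returns at 28 and makes steps 7, 15 and 16 unnecessary.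

**Further compounds**

F1 | step 2 | racemic (2,2,6-trimethyl-7-oxabicyclo[4.1.0]heptan-1-yl)methanol | OCC12OC1(C)CCCC2(C)C
F2 | step 2 | [(1S,6S)-2,2,6-trimethyl-7-oxabicyclo[4.1.0]heptan-1-yl]methyl (2S)-2-methoxy-2-phenylacetate | CO[C@H](C(=O)OC[C@@]1(O2)C(C)(C)CCC[C@@]12C)c1ccccc1
F3 | step 5 | (3E)-4-[(1R,2R)-1,2-dihydroxy-2,6,6-trimethylcyclohexyl]but-3-en-2-one | CC(=O)/C=C/[C@@]1(O)C(C)(C)CCC[C@@]1(C)O
F4 | step 17 | (1R,2R)-1-[(1E,3E)-5-chloro-3-methylpenta-1,3-dien-1-yl]-2,6,6-trimethylcyclohexane-1,2-diol | ClC/C=C(C)/C=C/[C@@]1(O)C(C)(C)CCC[C@@]1(C)O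
F5 | step 17 | diethyl {(2E,4E)-5-[(1R,2R)-1,2-dihydroxy-2,6,6-trimethylcyclohexyl]-3-methylpenta-2,4-dien-1-yl}phosphonate | CCOP(=O)(OCC)C/C=C(C)/C=C/[C@@]1(O)C(C)(C)CCC[C@@]1(C)O
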